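The whole plan rests on disconnecting the bond from lactone carbon C5 to the first CH2 of the side chain. In the butyrolactone (ring atoms O1, C2, C3, C4, C5), C5 is bonded to O1 and lies beside carboxyl-bearing C4. With a carboxyl on C5 instead of the chain, the ring is the lactone of natural (2R,3S)-isocitric acid, C4 already correct, and the chain is decarboxylated hexadecanedioic acid. A single nickel-electrocatalysed doubly decarboxylative coupling therefore grafts the complete C15 acid chain onto the chiral-pool lactone and sets C5 trans to C4. Its precursor is the cis lactone carrying an N-hydroxyphthalimide ester at the carbinol carbon and a neighbouring tert-butyl ester.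

Key step: step 7

Assumption: 1 is used as the free acid; material supplied as the monopotassium salt would first be passed through a sulfonic acid ion-exchange resin.

Numbering remark: the paragraph above uses the target's lactone numbering (O1, C2 carbonyl, C3, C4, C5). The systematic names count the ring the other way (5-oxotetrahydrofuran), so target C5 is C2 of the names and target C4 is C3 of the names. The carbinol carbon is (2R) both in the cis compounds 2 to 7 and in the trans compounds 10 to 14 only because the substituent priorities change; its spatial arrangement is inverted in step 7.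

Step 1
Reactants: 1 (2R,3S)-isocitric acid
Product: 2 (2R,3S)-5-oxotetrahydrofuran-2,3-dicarboxylic acid (cis isocitric acid lactone)
Conditions: cat. HCl, H2O, evaporate; neat, 100–110 °C, reduced pressure
Reagents that add atoms: none
Why: Acid-promoted dehydrative gamma-lactonisation (intramolecular Fischer esterification) of the C2 hydroxyl onto the CH2CO2H arm should close the five-membered ring without touching either stereocentre, which leaves the two remaining carboxyls cis.

Step 2
Reactants: 2 (2R,3S)-5-oxotetrahydrofuran-2,3-dicarboxylic acid
Product: 4 (2R,3S)-2-(benzyloxycarbonyl)-5-oxotetrahydrofuran-3-carboxylic acid, via bicyclic lactone anhydride 3 (not isolated)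
Conditions: (CF3CO)2O, 0 °C to rt, evaporate (toluene chase); BnOH (1.05 equiv), THF, 0 °C to rt, no base; recrystallise
Reagents that add atoms: benzyl alcohol, OCc1ccccc1
Why: Dehydration of the cis diacid gives the moisture-sensitive cis-fused cyclic anhydride, and base-free alcoholysis (nucleophilic acyl substitution) should open it at the carbonyl on the oxygen-bearing carbon, the more electrophilic one as in the alcoholysis of O-acylmalic anhydrides, while the cis ring fusion locks both stereocentres and crystallisation removes any minor regioisomer.

Step 3
Reactants: 4 (2R,3S)-2-(benzyloxycarbonyl)-5-oxotetrahydrofuran-3-carboxylic acid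
Product: 5 2-benzyl 3-tert-butyl (2R,3S)-5-oxotetrahydrofuran-2,3-dicarboxylate
Conditions: tert-butyl 2,2,2-trichloroacetimidate (2 equiv), cat. BF3·OEt2, CH2Cl2/cyclohexane, rt
Reagents that add atoms: tert-butyl 2,2,2-trichloroacetimidate, CC(C)(C)OC(=N)C(Cl)(Cl)Cl
Why: Acid-catalysed tert-butylation of a carboxylic acid with the trichloroacetimidate (tert-butyl cation transfer) should esterify the C3 acid under non-basic conditions that leave the benzyl ester, the lactone and both stereocentres untouched.

Step 4
Reactants: 5 2-benzyl 3-tert-butyl (2R,3S)-5-oxotetrahydrofuran-2,3-dicarboxylate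
Product: 6 (2R,3S)-3-(tert-butoxycarbonyl)-5-oxotetrahydrofuran-2-carboxylic acid
Conditions: H2 (1 atm), 10% Pd/C, EtOAc, rt
Reagents that add atoms: none
Why: Catalytic hydrogenolysis cleaves only the benzylic C–O bond, so the C2 acid should be freed while the tert-butyl ester, the lactone and the stereocentres stay intact.

Step 5
Reactants: 6 (2R,3S)-3-(tert-butoxycarbonyl)-5-oxotetrahydrofuran-2-carboxylic acid
Product: 7 3-tert-butyl 2-(1,3-dioxoisoindolin-2-yl) (2R,3S)-5-oxotetrahydrofuran-2,3-dicarboxylate (ring redox-active ester)
Conditions: N-hydroxyphthalimide (1.1 equiv), N,N'-diisopropylcarbodiimide (1.1 equiv), CH2Cl2, 0 °C to rt, no added base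
Reagents that add atoms: N-hydroxyphthalimide, O=C1c2ccccc2C(=O)N1O
Why: Steglich-type carbodiimide esterification with the acidic N-hydroxyphthalimide needs no amine base, which protects the ester-bearing stereocentre, and any epimerisation at the activated carbinol carbon is harmless because that centre becomes planar in step 7.

Step 6
Reactants: 8 16-tert-butoxy-16-oxohexadecanoic acid (hexadecanedioic acid mono-tert-butyl ester)
Product: 9 1-tert-butyl 16-(1,3-dioxoisoindolin-2-yl) hexadecanedioate (chain redox-active ester)
Conditions: N-hydroxyphthalimide, N,N'-diisopropylcarbodiimide, cat. 4-(dimethylamino)pyridine, CH2Cl2, rt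
Reagents that add atoms: N-hydroxyphthalimide, O=C1c2ccccc2C(=O)N1O
Why: Steglich esterification of an unhindered primary acid with N-hydroxyphthalimide is routine and the remote tert-butyl ester is inert to it.

Step 7
Reactants: 7 3-tert-butyl 2-(1,3-dioxoisoindolin-2-yl) (2R,3S)-5-oxotetrahydrofuran-2,3-dicarboxylate; 9 1-tert-butyl 16-(1,3-dioxoisoindolin-2-yl) hexadecanedioate
Product: 10 tert-butyl (2R,3S)-2-(15-tert-butoxy-15-oxopentadecyl)-5-oxotetrahydrofuran-3-carboxylate (trans)
Conditions: 7 (1 equiv), 9 (3 equiv), NiCl2·6H2O (20 mol%), 2,2':6',2''-terpyridine (20 mol%), AgNO3 (0.3 equiv), NMP, Mg anode, reticulated vitreous carbon cathode, undivided cell, constant current, rt; aq. NH4Cl work-up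
Reagents that add atoms: none
Why: Each N-acyloxyphthalimide takes up one electron (from the cathode or from reduced nickel) and fragments into phthalimide anion, CO2 and a carbon radical, here the primary chain radical and the secondary alpha-acyloxy radical at the lactone carbinol carbon; the nickel–terpyridine catalyst binds the two radicals one after the other and reductive elimination from the dialkylnickel species forms the sp3–sp3 bond. The closest known reaction type is the nickel-electrocatalytic doubly decarboxylative cross-coupling of two redox-active esters, established for secondary alpha-oxy ring acids with primary acids, including trans-selective alkylation of tartrate-derived cyclic esters. No ring closes, so no mode of closure is involved, and the lactone, both tert-butyl esters and the ester-bearing stereocentre are spectators under these neutral reductive conditions. The one new stereocentre (the carbinol carbon, C5 of the target) is set at the planar ring radical stage by the bulky tert-butoxycarbonyl group on the neighbouring carbon, which blocks its own face so that the chain should enter anti and give the trans lactone whatever the configuration of 7 at the activated carbon. The step needs cross-coupling over homocoupling and trans over cis selectivity: the pairing of a primary radical with a stabilised secondary alpha-oxy radical, together with the threefold excess of the cheap partner 9, secures the first, and the neighbouring tert-butyl ester the second.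

Step 8
Reactants: 10 tert-butyl (2R,3S)-2-(15-tert-butoxy-15-oxopentadecyl)-5-oxotetrahydrofuran-3-carboxylate
Product: 11 (2R,3S)-2-(14-carboxytetradecyl)-5-oxotetrahydrofuran-3-carboxylic acid (trans paraconic diacid)
Conditions: CF3CO2H/CH2Cl2 (1:1), rt
Reagents that add atoms: none
Why: Acidolysis of tert-butyl esters (loss of the tert-butyl cation) should remove both ester groups in one operation, and the gamma-lactone and the trans stereocentres are stable to trifluoroacetic acid.

Step 9
Reactants: 11 (2R,3S)-2-(14-carboxytetradecyl)-5-oxotetrahydrofuran-3-carboxylic acid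
Product: 12 (2R,3S)-2-(14-carboxytetradecyl)-5-oxotetrahydrofuran-3,4-dicarboxylic acid (epimers at the new carboxyl-bearing carbon)
Conditions: methoxymagnesium methyl carbonate MeOMgOCO2Me (2 M in DMF, large excess), 130–135 °C, N2; then cold aq. HCl, extract; crude used at once
Reagents that add atoms: methoxymagnesium methyl carbonate, COC(=O)O[Mg]OC
Why: Alpha-carboxylation with magnesium methyl carbonate traps the lactone enolate as a chelated magnesium malonate-type salt, while the ring carboxyl and the chain carboxyl sit as carboxylates, which shields the hydrogen on the carboxyl-bearing ring carbon from enolisation, as in the standard conversion of trans paraconic acids.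

Step 10
Reactants: 12 (2R,3S)-2-(14-carboxytetradecyl)-5-oxotetrahydrofuran-3,4-dicarboxylic acid
Product: 14 (2R,3S)-2-(14-carboxytetradecyl)-4-methylidene-5-oxotetrahydrofuran-3-carboxylic acid (target CNP0222442.1), via Mannich base 13 (not isolated)
Conditions: 37% aq. HCHO, N-methylaniline, NaOAc, AcOH, rt
Reagents that add atoms: formaldehyde, C=O
Why: In this decarboxylative Mannich methylenation the malonic-type acid should add to the iminium ion from formaldehyde and N-methylaniline, and the adduct should lose CO2 and the amine to leave the exocyclic methylene under buffered, weakly acidic conditions that do not disturb the two stereocentres.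

Compound list
1 | (2R,3S)-isocitric acid | OC(=O)C[C@H](C(=O)O)[C@@H](O)C(=O)O | starting material
2 | (2R,3S)-5-oxotetrahydrofuran-2,3-dicarboxylic acid (cis isocitric acid lactone) | C1C(=O)O[C@@H](C(=O)O)[C@H]1C(=O)O | intermediate
3 | (3aS,6aR)-dihydrofuro[3,4-b]furan-2,4,6(3H)-trione (cis-fused bicyclic lactone anhydride, configuration of 2 retained) | C1C(=O)O[C@H]2C(=O)OC(=O)[C@@H]12 | intermediate (not isolated)
4 | (2R,3S)-2-(benzyloxycarbonyl)-5-oxotetrahydrofuran-3-carboxylic acid (cis) | C1C(=O)O[C@@H](C(=O)OCc2ccccc2)[C@H]1C(=O)O | intermediate
5 | 2-benzyl 3-tert-butyl (2R,3S)-5-oxotetrahydrofuran-2,3-dicarboxylate (cis) | C1C(=O)O[C@@H](C(=O)OCc2ccccc2)[C@H]1C(=O)OC(C)(C)C | intermediate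
6 | (2R,3S)-3-(tert-butoxycarbonyl)-5-oxotetrahydrofuran-2-carboxylic acid (cis) | C1C(=O)O[C@@H](C(=O)O)[C@H]1C(=O)OC(C)(C)C | intermediate
7 | 3-tert-butyl 2-(1,3-dioxoisoindolin-2-yl) (2R,3S)-5-oxotetrahydrofuran-2,3-dicarboxylate (cis, ring redox-active ester) | C1C(=O)O[C@@H](C(=O)ON2C(=O)c3ccccc3C2=O)[C@H]1C(=O)OC(C)(C)C | intermediate
8 | 16-tert-butoxy-16-oxohexadecanoic acid (hexadecanedioic acid mono-tert-butyl ester) | OC(=O)CCCCCCCCCCCCCCC(=O)OC(C)(C)C | starting material
9 | 1-tert-butyl 16-(1,3-dioxoisoindolin-2-yl) hexadecanedioate (chain redox-active ester) | O=C1c2ccccc2C(=O)N1OC(=O)CCCCCCCCCCCCCCC(=O)OC(C)(C)C | intermediate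
10 | tert-butyl (2R,3S)-2-(15-tert-butoxy-15-oxopentadecyl)-5-oxotetrahydrofuran-3-carboxylate (trans) | C1C(=O)O[C@H](CCCCCCCCCCCCCCC(=O)OC(C)(C)C)[C@H]1C(=O)OC(C)(C)C | intermediate
11 | (2R,3S)-2-(14-carboxytetradecyl)-5-oxotetrahydrofuran-3-carboxylic acid (trans) | C1C(=O)O[C@H](CCCCCCCCCCCCCCC(=O)O)[C@H]1C(=O)O | intermediate
12 | (2R,3S)-2-(14-carboxytetradecyl)-5-oxotetrahydrofuran-3,4-dicarboxylic acid (C4 epimers) | OC(=O)C1C(=O)O[C@H](CCCCCCCCCCCCCCC(=O)O)[C@H]1C(=O)O | intermediate
13 | (2R,3S)-2-(14-carboxytetradecyl)-4-[(N-methylanilino)methyl]-5-oxotetrahydrofuran-3,4-dicarboxylic acid (Mannich base, C4 epimers) | CN(c1ccccc1)CC1(C(=O)O)C(=O)O[C@H](CCCCCCCCCCCCCCC(=O)O)[C@H]1C(=O)O | intermediate (not isolated)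
14 | (2R,3S)-2-(14-carboxytetradecyl)-4-methylidene-5-oxotetrahydrofuran-3-carboxylic acid (trans; C4 S and C5 R in the lactone numbering of the target) | C=C1C(=O)O[C@H](CCCCCCCCCCCCCCC(=O)O)[C@H]1C(=O)O | target

Total step count: 10. Longest linear sequence: 9 steps (1 to 14 through steps 1–5 and 7–10); step 6 is the one-step side branch.

Steps most likely to fail

Step 7. What may go wrong is homocoupling of the two radical precursors outrunning the cross-coupling, beta-hydride loss from the ring carbon–nickel intermediate, or weak facial discrimination at the planar ring radical. The fallback is a metallaphotoredox decarboxylative sp3–sp3 alkylation, in which only the ring acid is a radical source and the chain enters as an alkyl bromide by oxidative addition, so that cross-selectivity no longer depends on sorting two radicals. It sets out from acid 6. Purchased 15-bromopentadecanoic acid F1 would be esterified with tert-butyl 2,2,2-trichloroacetimidate and cat. BF3·OEt2 to tert-butyl 15-bromopentadecanoate F2. Acid 6 and F2 would then be irradiated with blue LEDs in MeCN in the presence of Ir[dF(CF3)ppy]2(dtbbpy)PF6, NiCl2·DME, 4,4'-dimethoxy-2,2'-bipyridine, K2CO3 and a little water. This should give the trans diester through the same ring radical, and the route is rejoined at 10.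

Step 2. What may go wrong is attack of the alcohol at both anhydride carbonyls (insufficient regioselectivity) or hydrolysis of the anhydride back to the diacid by adventitious water. The fallback tells the two carboxyls apart by acidity instead of by carbonyl electrophilicity. It sets out from diacid 2. One equivalent of NaHCO3 in DMF should deprotonate mainly the more acidic carboxyl on the oxygen-bearing carbon, and O-alkylation of this monocarboxylate with benzyl bromide (1 equiv, rt) should give the monoester directly. Dibenzyl ester and unreacted diacid would be removed by acid–base extraction. The fallback makes no new compound (F0) and rejoins the route at 4.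

Step 9. What may go wrong is incomplete carboxylation, or lactone opening and epimerisation beside the ring carboxylate during long heating in the basic carbonate medium. The fallback is aminomethylation of the lactone enolate at the protected stage. It sets out from diester 10. LiN(SiMe3)2 in THF at −78 °C should deprotonate the lactone alpha-CH2, which is markedly more acidic than the alpha-hydrogens of the two tert-butyl esters. Trapping with dimethylmethylideneammonium iodide should give the dimethylaminomethyl lactone F3. Quaternisation with MeI would give the trimethylammonium iodide F4, which on stirring with aqueous NaHCO3 and CH2Cl2 should eliminate trimethylamine to the alpha-methylene di-tert-butyl ester F5. CF3CO2H/CH2Cl2 would then remove both tert-butyl esters, and the route is rejoined at the target 14.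

Further compounds
F1 | step 7 | 15-bromopentadecanoic acid (bought for the fallback) | OC(=O)CCCCCCCCCCCCCCBr
F2 | step 7 | tert-butyl 15-bromopentadecanoate | CC(C)(C)OC(=O)CCCCCCCCCCCCCCBr
F0 | step 2 | none | none
F3 | step 9 | tert-butyl (2R,3S)-2-(15-tert-butoxy-15-oxopentadecyl)-4-[(dimethylamino)methyl]-5-oxotetrahydrofuran-3-carboxylate (C4 epimers) | CN(C)CC1C(=O)O[C@H](CCCCCCCCCCCCCCC(=O)OC(C)(C)C)[C@H]1C(=O)OC(C)(C)C
F4 | step 9 | {[(4S,5R)-4-(tert-butoxycarbonyl)-5-(15-tert-butoxy-15-oxopentadecyl)-2-oxotetrahydrofuran-3-yl]methyl}trimethylammonium iodide | C[N+](C)(C)CC1C(=O)O[C@H](CCCCCCCCCCCCCCC(=O)OC(C)(C)C)[C@H]1C(=O)OC(C)(C)C.[I-]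
F5 | step 9 | tert-butyl (2R,3S)-2-(15-tert-butoxy-15-oxopentadecyl)-4-methylidene-5-oxotetrahydrofuran-3-carboxylate | C=C1C(=O)O[C@H](CCCCCCCCCCCCCCC(=O)OC(C)(C)C)[C@H]1C(=O)OC(C)(C)C
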